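**Plan**

- Cuts: the stilbene bond at ring B C4, the two C(sp3)–C(sp2) bonds ring B C3–ring A C4 and ring A C3–ring C C4, and the ring C C3–(3,5-dihydroxyphenyl) bond. What remains is three copies of one trans-2-(4-oxyphenyl)-2,3-dihydrobenzofuran-3-carboxylic acid oxygenated at C4 and C6.
- Enabling feature: ring A (O1, C2 with its 4-hydroxyphenyl group, C3 and the benzo ring C3a–C7a with oxygen at C6) is (2S)-naringenin once the chromanone carbonyl carbon is pushed out of the ring onto C3. The naringenin C5 oxygen marks ring A C4. Rings B and C repeat the pattern in the (2R) series.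
- Forward: each dihydrofuran ring arises by oxidative 1,2-aryl-shift ring contraction of a protected naringenin (ring A in step 3, the ring B/C unit in step 8). The extruded carbon, as a redox-active ester, is then exchanged for an aryl group under nickel catalysis.
- The chain is joined C → A → B: 3,5-bis(silyloxy)phenyl onto the ring C unit, C4 benzyl ether to triflate, coupling with the ring A ester, the same again with the ring B ester, then a Heck reaction with the catechol styrene and one global deprotection.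
- Stereochemistry: C2 of every ring comes from the chiral pool ((2S)- and (2R)-naringenin). Each C3 is set trans to its C2 aryl group when the benzylic radical is captured by nickel. The E alkene comes from the Heck reaction.

Key step: step 3

Remark: (2R)-naringenin is taken to be purchasable enantiopure like its (2S) antipode (both are separable from the racemate on chiral stationary phases). Piv = 2,2-dimethylpropanoyl, TBS = tert-butyldimethylsilyl, Tf = trifluoromethanesulfonyl, dtbbpy = 4,4'-di-tert-butyl-2,2'-bipyridine; every dihydrobenzofuran is numbered O1, C2, C3, C3a, C4–C7, C7a.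

**Route**

Step 1
Reactants: 1 (2S)-naringenin
Product: 2 (2S)-5-hydroxy-7-(pivaloyloxy)-2-[4-(pivaloyloxy)phenyl]chroman-4-one
Conditions: PivCl (2.2 equiv), pyridine, CH2Cl2, 0 °C
Reagents that add atoms: pivaloyl chloride CC(C)(C)C(=O)Cl
Why: Selective O-acylation of the C7 and C4' phenols, the C5 phenol being held back by its hydrogen bond to the C4 carbonyl; the weak base at 0 °C should not open the pyranone to the chalcone, so C2 is kept.

Step 2
Reactants: 2 (2S)-5-hydroxy-7-(pivaloyloxy)-2-[4-(pivaloyloxy)phenyl]chroman-4-one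
Product: 3 (2S)-5-(benzyloxy)-7-(pivaloyloxy)-2-[4-(pivaloyloxy)phenyl]chroman-4-one
Conditions: BnOH, PPh3, DIAD, THF, 0 → 25 °C
Reagents that add atoms: benzyl alcohol OCc1ccccc1
Why: Mitsunobu etherification of the chelated ortho-acyl phenol under near-neutral conditions, which avoids the carbonate bases that open 5-alkoxyflavanones to chalcones and would racemise C2.

Step 3
Reactants: 3 (2S)-5-(benzyloxy)-7-(pivaloyloxy)-2-[4-(pivaloyloxy)phenyl]chroman-4-one
Product: 5 methyl (2S,3S)-4-(benzyloxy)-6-(pivaloyloxy)-2-[4-(pivaloyloxy)phenyl]-2,3-dihydrobenzofuran-3-carboxylate, via enol ether 4 (not isolated)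
Conditions: PhI(OH)OTs (1.2 equiv), HC(OMe)3–MeOH, H2SO4 (cat.), 0 → 25 °C
Reagents that add atoms: trimethyl orthoformate COC(OC)OC, methanol CO
Why: Acid and orthoformate turn the ketone into enol ether 4, which the trivalent iodine reagent attacks at C3 on the face away from the C2 aryl group; methanol adds at C4, and the benzo carbon C4a then migrates from C4 to C3 anti-periplanar to the departing iodobenzene, leaving a dimethoxycarbenium ion that is collected as the methyl ester. This is the known hypervalent-iodine (or Tl(NO3)3) oxidative ring contraction of flavanones to trans-2-aryl-2,3-dihydrobenzofuran-3-carboxylates. The furan ring of ring A is closed not by a cyclisation but by this 1,2-aryl shift, which contracts the six-membered pyranone and forms the C3–C3a bond. The new C3 centre is controlled by the C2 aryl group: the pseudo-equatorial iodanyl group sits trans to it and the shift inverts C3, so the ester should end trans (2S,3S), which is also the more stable isomer. The step needs migration of C4a rather than the shift of the C2 aryl group to C3 (isoflavone), dehydrogenation to the flavone or ionisation of the C2–O bond; O1 and the C5 benzyloxy group flank C4a as donors, whereas the pivalate makes the C2 aryl group a poor migrating and cation-stabilising group. The C7 pivalate tempers the benzo ring against direct attack by the iodine reagent without removing these two donors.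

Step 4
Reactants: 5 methyl (2S,3S)-4-(benzyloxy)-6-(pivaloyloxy)-2-[4-(pivaloyloxy)phenyl]-2,3-dihydrobenzofuran-3-carboxylate
Product: 6 (2S,3S)-4-(benzyloxy)-6-(pivaloyloxy)-2-[4-(pivaloyloxy)phenyl]-2,3-dihydrobenzofuran-3-carboxylic acid
Conditions: LiI, EtOAc, reflux; then 1 M HCl
Reagents that add atoms: none
Why: Nucleophilic (SN2) O-demethylation of the methyl ester by iodide attacks only the methyl carbon, so the two aryl pivalates, which hydroxide would not spare, and the benzyl ether should survive; C3 may equilibrate, but trans is the stable isomer and the centre is made anew in step 15.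

Step 5
Reactants: 6 (2S,3S)-4-(benzyloxy)-6-(pivaloyloxy)-2-[4-(pivaloyloxy)phenyl]-2,3-dihydrobenzofuran-3-carboxylic acid
Product: 7 1,3-dioxoisoindolin-2-yl (2S,3S)-4-(benzyloxy)-6-(pivaloyloxy)-2-[4-(pivaloyloxy)phenyl]-2,3-dihydrobenzofuran-3-carboxylate
Conditions: N-hydroxyphthalimide, DIC, DMAP (cat.), CH2Cl2, 25 °C
Reagents that add atoms: N-hydroxyphthalimide O=C1c2ccccc2C(=O)N1O
Why: Carbodiimide (Steglich-type) esterification gives the redox-active ester needed for radical decarboxylation.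

Step 6
Reactants: 8 (2R)-naringenin
Product: 9 (2R)-5-hydroxy-7-(pivaloyloxy)-2-[4-(pivaloyloxy)phenyl]chroman-4-one
Conditions: PivCl (2.2 equiv), pyridine, CH2Cl2, 0 °C
Reagents that add atoms: pivaloyl chloride CC(C)(C)C(=O)Cl
Why: Selective O-acylation as in step 1, in the mirror-image series.

Step 7
Reactants: 9 (2R)-5-hydroxy-7-(pivaloyloxy)-2-[4-(pivaloyloxy)phenyl]chroman-4-one
Product: 10 (2R)-5-(benzyloxy)-7-(pivaloyloxy)-2-[4-(pivaloyloxy)phenyl]chroman-4-one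
Conditions: BnOH, PPh3, DIAD, THF, 0 → 25 °C
Reagents that add atoms: benzyl alcohol OCc1ccccc1
Why: Mitsunobu etherification as in step 2.

Step 8
Reactants: 10 (2R)-5-(benzyloxy)-7-(pivaloyloxy)-2-[4-(pivaloyloxy)phenyl]chroman-4-one
Product: 12 methyl (2R,3R)-4-(benzyloxy)-6-(pivaloyloxy)-2-[4-(pivaloyloxy)phenyl]-2,3-dihydrobenzofuran-3-carboxylate, via enol ether 11 (not isolated)
Conditions: PhI(OH)OTs (1.2 equiv), HC(OMe)3–MeOH, H2SO4 (cat.), 0 → 25 °C
Reagents that add atoms: trimethyl orthoformate COC(OC)OC, methanol CO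
Why: The same hypervalent-iodine oxidative 1,2-aryl-shift ring contraction as in step 3, giving the trans (2R,3R) ester that serves for both ring B and ring C.

Step 9
Reactants: 12 methyl (2R,3R)-4-(benzyloxy)-6-(pivaloyloxy)-2-[4-(pivaloyloxy)phenyl]-2,3-dihydrobenzofuran-3-carboxylate
Product: 13 (2R,3R)-4-(benzyloxy)-6-(pivaloyloxy)-2-[4-(pivaloyloxy)phenyl]-2,3-dihydrobenzofuran-3-carboxylic acid
Conditions: LiI, EtOAc, reflux; then 1 M HCl
Reagents that add atoms: none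
Why: Nucleophilic O-demethylation by iodide as in step 4.

Step 10
Reactants: 13 (2R,3R)-4-(benzyloxy)-6-(pivaloyloxy)-2-[4-(pivaloyloxy)phenyl]-2,3-dihydrobenzofuran-3-carboxylic acid
Product: 14 1,3-dioxoisoindolin-2-yl (2R,3R)-4-(benzyloxy)-6-(pivaloyloxy)-2-[4-(pivaloyloxy)phenyl]-2,3-dihydrobenzofuran-3-carboxylate
Conditions: N-hydroxyphthalimide, DIC, DMAP (cat.), CH2Cl2, 25 °C
Reagents that add atoms: N-hydroxyphthalimide O=C1c2ccccc2C(=O)N1O
Why: Carbodiimide esterification as in step 5; this redox-active ester is used in steps 12 and 18.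

Step 11
Reactants: 15 5-bromoresorcinol
Product: 16 1-bromo-3,5-bis(tert-butyldimethylsilyloxy)benzene
Conditions: TBSCl, imidazole, DMF, 25 °C
Reagents that add atoms: tert-butyldimethylsilyl chloride CC(C)(C)[Si](C)(C)Cl
Why: Standard O-silylation of phenols; silyl ethers fall in the final basic methanolysis together with the pivalates.

Step 12
Reactants: 14 1,3-dioxoisoindolin-2-yl (2R,3R)-4-(benzyloxy)-6-(pivaloyloxy)-2-[4-(pivaloyloxy)phenyl]-2,3-dihydrobenzofuran-3-carboxylate; 16 1-bromo-3,5-bis(tert-butyldimethylsilyloxy)benzene (3 equiv)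
Product: 19 (2R,3R)-4-(benzyloxy)-3-[3,5-bis(tert-butyldimethylsilyloxy)phenyl]-6-(pivaloyloxy)-2-[4-(pivaloyloxy)phenyl]-2,3-dihydrobenzofuran, via aryllithium 17 (not isolated), via arylzinc chloride 18 (not isolated)
Conditions: 16, n-BuLi, THF, −78 °C; ZnCl2, −78 → 25 °C; then 14, NiCl2(dme) (20 mol%), dtbbpy (40 mol%), THF–DMF, 25 °C
Reagents that add atoms: none
Why: Nickel-catalysed decarboxylative Negishi-type arylation of a redox-active ester: electron transfer releases CO2 and phthalimide anion, and the planar benzylic C3 radical is captured by the arylnickel species on the face away from the C2 aryl group, so the new C3–aryl bond should be set trans (2R,3R) under control of C2; the C2–O bond is held out of alignment for β-aryloxide loss by the five-membered ring.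

Step 13
Reactants: 19 (2R,3R)-4-(benzyloxy)-3-[3,5-bis(tert-butyldimethylsilyloxy)phenyl]-6-(pivaloyloxy)-2-[4-(pivaloyloxy)phenyl]-2,3-dihydrobenzofuran
Product: 20 (2R,3R)-3-[3,5-bis(tert-butyldimethylsilyloxy)phenyl]-4-hydroxy-6-(pivaloyloxy)-2-[4-(pivaloyloxy)phenyl]-2,3-dihydrobenzofuran
Conditions: H2 (1 atm), 10% Pd/C, EtOAc, 25 °C
Reagents that add atoms: none
Why: Hydrogenolysis of the benzyl ether; the aryl pivalates, the aryl silyl ethers and the ring C2–O bond, deactivated by the acylated aryl group, should be left intact.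

Step 14
Reactants: 20 (2R,3R)-3-[3,5-bis(tert-butyldimethylsilyloxy)phenyl]-4-hydroxy-6-(pivaloyloxy)-2-[4-(pivaloyloxy)phenyl]-2,3-dihydrobenzofuran
Product: 21 (2R,3R)-3-[3,5-bis(tert-butyldimethylsilyloxy)phenyl]-6-(pivaloyloxy)-2-[4-(pivaloyloxy)phenyl]-2,3-dihydrobenzofuran-4-yl trifluoromethanesulfonate (ring C triflate)
Conditions: Tf2O, pyridine, CH2Cl2, 0 °C
Reagents that add atoms: trifluoromethanesulfonic anhydride O=S(=O)(OS(=O)(=O)C(F)(F)F)C(F)(F)F
Why: O-Sulfonylation of the phenol turns the former naringenin C5 oxygen into the leaving group for the C4–C bond.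

Step 15
Reactants: 7 1,3-dioxoisoindolin-2-yl (2S,3S)-4-(benzyloxy)-6-(pivaloyloxy)-2-[4-(pivaloyloxy)phenyl]-2,3-dihydrobenzofuran-3-carboxylate (1.5 equiv); 21 ring C triflate
Product: 22 dimer benzyl ether: (2S,3S)-4-(benzyloxy)-6-(pivaloyloxy)-2-[4-(pivaloyloxy)phenyl]-2,3-dihydrobenzofuran (ring A) bonded from C3 to C4 of (2R,3R)-3-[3,5-bis(tert-butyldimethylsilyloxy)phenyl]-6-(pivaloyloxy)-2-[4-(pivaloyloxy)phenyl]-2,3-dihydrobenzofuran (ring C)
Conditions: NiBr2(dme) (10 mol%), dtbbpy (10 mol%), Zn dust, LiBr, DMA, 25 °C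
Reagents that add atoms: none
Why: Nickel-catalysed decarboxylative reductive cross-electrophile coupling of a redox-active ester with an aryl triflate: the arylnickel species formed from 21 captures the ring A C3 benzylic radical on the face away from the ring A C2 aryl group, so ring A C3 should be set trans (2S,3S) while the ring C centres are not touched.

Step 16
Reactants: 22 dimer benzyl ether
Product: 23 dimer phenol: 22 with a free hydroxyl group at ring A C4
Conditions: H2 (1 atm), 10% Pd/C, EtOAc, 25 °C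
Reagents that add atoms: none
Why: Hydrogenolysis of the benzyl ether as in step 13; no alkene or sulfonate is present at this stage.

Step 17
Reactants: 23 dimer phenol
Product: 24 dimer triflate: 23 with ring A C4–OTf
Conditions: Tf2O, pyridine, CH2Cl2, 0 °C
Reagents that add atoms: trifluoromethanesulfonic anhydride O=S(=O)(OS(=O)(=O)C(F)(F)F)C(F)(F)F
Why: O-Sulfonylation of the phenol as in step 14.

Step 18
Reactants: 14 1,3-dioxoisoindolin-2-yl (2R,3R)-4-(benzyloxy)-6-(pivaloyloxy)-2-[4-(pivaloyloxy)phenyl]-2,3-dihydrobenzofuran-3-carboxylate (2 equiv); 24 dimer triflate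
Product: 25 trimer benzyl ether: 24 in which the ring A C4 triflate is replaced by C3 of (2R,3R)-4-(benzyloxy)-6-(pivaloyloxy)-2-[4-(pivaloyloxy)phenyl]-2,3-dihydrobenzofuran (ring B)
Conditions: NiBr2(dme) (10 mol%), dtbbpy (10 mol%), Zn dust, LiBr, DMA, 25 → 40 °C
Reagents that add atoms: none
Why: The same decarboxylative reductive cross-electrophile coupling as in step 15; the ring B C3 radical is captured trans to the ring B C2 aryl group, which should set ring B as (2R,3R).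

Step 19
Reactants: 25 trimer benzyl ether
Product: 26 trimer phenol: 25 with a free hydroxyl group at ring B C4
Conditions: H2 (1 atm), 10% Pd/C, EtOAc, 25 °C
Reagents that add atoms: none
Why: Hydrogenolysis of the last benzyl ether, placed before the stilbene alkene is introduced.

Step 20
Reactants: 26 trimer phenol
Product: 27 trimer triflate: 26 with ring B C4–OTf
Conditions: Tf2O, pyridine, CH2Cl2, 0 °C
Reagents that add atoms: trifluoromethanesulfonic anhydride O=S(=O)(OS(=O)(=O)C(F)(F)F)C(F)(F)F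
Why: O-Sulfonylation of the phenol as in step 14.

Step 21
Reactants: 28 3,4-dihydroxybenzaldehyde
Product: 29 3,4-bis(tert-butyldimethylsilyloxy)benzaldehyde
Conditions: TBSCl, imidazole, DMF, 25 °C
Reagents that add atoms: tert-butyldimethylsilyl chloride CC(C)(C)[Si](C)(C)Cl
Why: Standard O-silylation of the catechol.

Step 22
Reactants: 29 3,4-bis(tert-butyldimethylsilyloxy)benzaldehyde
Product: 30 3,4-bis(tert-butyldimethylsilyloxy)styrene
Conditions: Ph3PCH3Br, n-BuLi, THF, 0 °C; then 29, 0 → 25 °C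
Reagents that add atoms: methyltriphenylphosphonium bromide C[P+](c1ccccc1)(c1ccccc1)c1ccccc1.[Br-]
Why: Wittig methylenation of the aldehyde.

Step 23
Reactants: 27 trimer triflate; 30 3,4-bis(tert-butyldimethylsilyloxy)styrene (3 equiv)
Product: 31 protected tetramer: 27 in which the ring B C4 triflate is replaced by an (E)-2-[3,4-bis(tert-butyldimethylsilyloxy)phenyl]ethenyl group
Conditions: PdCl2(PPh3)2 (10 mol%), LiCl, Et3N, DMF, 90 °C
Reagents that add atoms: none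
Why: Mizoroki–Heck reaction of an aryl triflate with a styrene; chloride steers it onto the neutral pathway, so arylation should occur at the terminal carbon and give the E stilbene, and any silyl ether lost here is of no consequence because the next step removes them all.

Step 24
Reactants: 31 protected tetramer
Product: 32 CNP0099535.1
Conditions: NaOMe, MeOH–THF (degassed, argon), 0 → 25 °C; then AcOH
Reagents that add atoms: none
Why: Base-mediated methanolysis (transesterification) of the six aryl pivalates and methoxide cleavage of the four aryl silyl ethers in one operation, free of Lewis or Brønsted acid that could cyclise the stilbene onto a dihydrobenzofuran; no stereocentre is touched.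

**Compound list**

1 | (2S)-naringenin | O=C1C[C@@H](c2ccc(O)cc2)Oc2cc(O)cc(O)c21 | starting material
2 | (2S)-5-hydroxy-7-(pivaloyloxy)-2-[4-(pivaloyloxy)phenyl]chroman-4-one | O=C1C[C@@H](c2ccc(OC(=O)C(C)(C)C)cc2)Oc2cc(OC(=O)C(C)(C)C)cc(O)c21 | intermediate
3 | (2S)-5-(benzyloxy)-7-(pivaloyloxy)-2-[4-(pivaloyloxy)phenyl]chroman-4-one | O=C1C[C@@H](c2ccc(OC(=O)C(C)(C)C)cc2)Oc2cc(OC(=O)C(C)(C)C)cc(OCc3ccccc3)c21 | intermediate
4 | (2S)-5-(benzyloxy)-4-methoxy-7-(pivaloyloxy)-2-[4-(pivaloyloxy)phenyl]-2H-chromene (enol ether) | COC1=C[C@@H](c2ccc(OC(=O)C(C)(C)C)cc2)Oc2cc(OC(=O)C(C)(C)C)cc(OCc3ccccc3)c21 | intermediate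
5 | methyl (2S,3S)-4-(benzyloxy)-6-(pivaloyloxy)-2-[4-(pivaloyloxy)phenyl]-2,3-dihydrobenzofuran-3-carboxylate | CC(C)(C)C(=O)Oc1ccc([C@H]2Oc3cc(OC(=O)C(C)(C)C)cc(OCc4ccccc4)c3[C@@H]2C(=O)OC)cc1 | intermediate
6 | (2S,3S)-4-(benzyloxy)-6-(pivaloyloxy)-2-[4-(pivaloyloxy)phenyl]-2,3-dihydrobenzofuran-3-carboxylic acid | CC(C)(C)C(=O)Oc1ccc([C@H]2Oc3cc(OC(=O)C(C)(C)C)cc(OCc4ccccc4)c3[C@@H]2C(=O)O)cc1 | intermediate
7 | 1,3-dioxoisoindolin-2-yl (2S,3S)-4-(benzyloxy)-6-(pivaloyloxy)-2-[4-(pivaloyloxy)phenyl]-2,3-dihydrobenzofuran-3-carboxylate | CC(C)(C)C(=O)Oc1ccc([C@H]2Oc3cc(OC(=O)C(C)(C)C)cc(OCc4ccccc4)c3[C@@H]2C(=O)ON2C(=O)c3ccccc3C2=O)cc1 | intermediate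
8 | (2R)-naringenin | O=C1C[C@H](c2ccc(O)cc2)Oc2cc(O)cc(O)c21 | starting material
9 | (2R)-5-hydroxy-7-(pivaloyloxy)-2-[4-(pivaloyloxy)phenyl]chroman-4-one | O=C1C[C@H](c2ccc(OC(=O)C(C)(C)C)cc2)Oc2cc(OC(=O)C(C)(C)C)cc(O)c21 | intermediate
10 | (2R)-5-(benzyloxy)-7-(pivaloyloxy)-2-[4-(pivaloyloxy)phenyl]chroman-4-one | O=C1C[C@H](c2ccc(OC(=O)C(C)(C)C)cc2)Oc2cc(OC(=O)C(C)(C)C)cc(OCc3ccccc3)c21 | intermediate
11 | (2R)-5-(benzyloxy)-4-methoxy-7-(pivaloyloxy)-2-[4-(pivaloyloxy)phenyl]-2H-chromene (enol ether) | COC1=C[C@H](c2ccc(OC(=O)C(C)(C)C)cc2)Oc2cc(OC(=O)C(C)(C)C)cc(OCc3ccccc3)c21 | intermediate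
12 | methyl (2R,3R)-4-(benzyloxy)-6-(pivaloyloxy)-2-[4-(pivaloyloxy)phenyl]-2,3-dihydrobenzofuran-3-carboxylate | CC(C)(C)C(=O)Oc1ccc([C@@H]2Oc3cc(OC(=O)C(C)(C)C)cc(OCc4ccccc4)c3[C@H]2C(=O)OC)cc1 | intermediate
13 | (2R,3R)-4-(benzyloxy)-6-(pivaloyloxy)-2-[4-(pivaloyloxy)phenyl]-2,3-dihydrobenzofuran-3-carboxylic acid | CC(C)(C)C(=O)Oc1ccc([C@@H]2Oc3cc(OC(=O)C(C)(C)C)cc(OCc4ccccc4)c3[C@H]2C(=O)O)cc1 | intermediate
14 | 1,3-dioxoisoindolin-2-yl (2R,3R)-4-(benzyloxy)-6-(pivaloyloxy)-2-[4-(pivaloyloxy)phenyl]-2,3-dihydrobenzofuran-3-carboxylate | CC(C)(C)C(=O)Oc1ccc([C@@H]2Oc3cc(OC(=O)C(C)(C)C)cc(OCc4ccccc4)c3[C@H]2C(=O)ON2C(=O)c3ccccc3C2=O)cc1 | intermediate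
15 | 5-bromoresorcinol | Oc1cc(O)cc(Br)c1 | starting material
16 | 1-bromo-3,5-bis(tert-butyldimethylsilyloxy)benzene | CC(C)(C)[Si](C)(C)Oc1cc(Br)cc(O[Si](C)(C)C(C)(C)C)c1 | intermediate
17 | [3,5-bis(tert-butyldimethylsilyloxy)phenyl]lithium | [Li]c1cc(O[Si](C)(C)C(C)(C)C)cc(O[Si](C)(C)C(C)(C)C)c1 | intermediate
18 | [3,5-bis(tert-butyldimethylsilyloxy)phenyl]zinc chloride | Cl[Zn]c1cc(O[Si](C)(C)C(C)(C)C)cc(O[Si](C)(C)C(C)(C)C)c1 | intermediate
19 | (2R,3R)-4-(benzyloxy)-3-[3,5-bis(tert-butyldimethylsilyloxy)phenyl]-6-(pivaloyloxy)-2-[4-(pivaloyloxy)phenyl]-2,3-dihydrobenzofuran | CC(C)(C)C(=O)Oc1ccc([C@@H]2Oc3cc(OC(=O)C(C)(C)C)cc(OCc4ccccc4)c3[C@H]2c2cc(O[Si](C)(C)C(C)(C)C)cc(O[Si](C)(C)C(C)(C)C)c2)cc1 | intermediate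
20 | (2R,3R)-3-[3,5-bis(tert-butyldimethylsilyloxy)phenyl]-4-hydroxy-6-(pivaloyloxy)-2-[4-(pivaloyloxy)phenyl]-2,3-dihydrobenzofuran | CC(C)(C)C(=O)Oc1ccc([C@@H]2Oc3cc(OC(=O)C(C)(C)C)cc(O)c3[C@H]2c2cc(O[Si](C)(C)C(C)(C)C)cc(O[Si](C)(C)C(C)(C)C)c2)cc1 | intermediate
21 | (2R,3R)-3-[3,5-bis(tert-butyldimethylsilyloxy)phenyl]-6-(pivaloyloxy)-2-[4-(pivaloyloxy)phenyl]-2,3-dihydrobenzofuran-4-yl trifluoromethanesulfonate (ring C triflate) | CC(C)(C)C(=O)Oc1ccc([C@@H]2Oc3cc(OC(=O)C(C)(C)C)cc(OS(=O)(=O)C(F)(F)F)c3[C@H]2c2cc(O[Si](C)(C)C(C)(C)C)cc(O[Si](C)(C)C(C)(C)C)c2)cc1 | intermediate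
22 | dimer benzyl ether: (2S,3S)-4-(benzyloxy)-3-{(2R,3R)-3-[3,5-bis(tert-butyldimethylsilyloxy)phenyl]-6-(pivaloyloxy)-2-[4-(pivaloyloxy)phenyl]-2,3-dihydrobenzofuran-4-yl}-6-(pivaloyloxy)-2-[4-(pivaloyloxy)phenyl]-2,3-dihydrobenzofuran | CC(C)(C)C(=O)Oc1ccc([C@H]2Oc3cc(OC(=O)C(C)(C)C)cc(OCc4ccccc4)c3[C@@H]2c2cc(OC(=O)C(C)(C)C)cc3c2[C@@H](c2cc(O[Si](C)(C)C(C)(C)C)cc(O[Si](C)(C)C(C)(C)C)c2)[C@H](c2ccc(OC(=O)C(C)(C)C)cc2)O3)cc1 | intermediate
23 | dimer phenol: 22 with OH at ring A C4 | CC(C)(C)C(=O)Oc1ccc([C@H]2Oc3cc(OC(=O)C(C)(C)C)cc(O)c3[C@@H]2c2cc(OC(=O)C(C)(C)C)cc3c2[C@@H](c2cc(O[Si](C)(C)C(C)(C)C)cc(O[Si](C)(C)C(C)(C)C)c2)[C@H](c2ccc(OC(=O)C(C)(C)C)cc2)O3)cc1 | intermediate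
24 | dimer triflate: 22 with OTf at ring A C4 | CC(C)(C)C(=O)Oc1ccc([C@H]2Oc3cc(OC(=O)C(C)(C)C)cc(OS(=O)(=O)C(F)(F)F)c3[C@@H]2c2cc(OC(=O)C(C)(C)C)cc3c2[C@@H](c2cc(O[Si](C)(C)C(C)(C)C)cc(O[Si](C)(C)C(C)(C)C)c2)[C@H](c2ccc(OC(=O)C(C)(C)C)cc2)O3)cc1 | intermediate
25 | trimer benzyl ether: 24 with ring A C4 bonded to C3 of (2R,3R)-4-(benzyloxy)-6-(pivaloyloxy)-2-[4-(pivaloyloxy)phenyl]-2,3-dihydrobenzofuran (ring B) | CC(C)(C)C(=O)Oc1ccc([C@H]2Oc3cc(OC(=O)C(C)(C)C)cc([C@@H]4c5c(OCc6ccccc6)cc(OC(=O)C(C)(C)C)cc5O[C@H]4c4ccc(OC(=O)C(C)(C)C)cc4)c3[C@@H]2c2cc(OC(=O)C(C)(C)C)cc3c2[C@@H](c2cc(O[Si](C)(C)C(C)(C)C)cc(O[Si](C)(C)C(C)(C)C)c2)[C@H](c2ccc(OC(=O)C(C)(C)C)cc2)O3)cc1 | intermediate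
26 | trimer phenol: 25 with OH at ring B C4 | CC(C)(C)C(=O)Oc1ccc([C@H]2Oc3cc(OC(=O)C(C)(C)C)cc([C@@H]4c5c(O)cc(OC(=O)C(C)(C)C)cc5O[C@H]4c4ccc(OC(=O)C(C)(C)C)cc4)c3[C@@H]2c2cc(OC(=O)C(C)(C)C)cc3c2[C@@H](c2cc(O[Si](C)(C)C(C)(C)C)cc(O[Si](C)(C)C(C)(C)C)c2)[C@H](c2ccc(OC(=O)C(C)(C)C)cc2)O3)cc1 | intermediate
27 | trimer triflate: 25 with OTf at ring B C4 | CC(C)(C)C(=O)Oc1ccc([C@H]2Oc3cc(OC(=O)C(C)(C)C)cc([C@@H]4c5c(OS(=O)(=O)C(F)(F)F)cc(OC(=O)C(C)(C)C)cc5O[C@H]4c4ccc(OC(=O)C(C)(C)C)cc4)c3[C@@H]2c2cc(OC(=O)C(C)(C)C)cc3c2[C@@H](c2cc(O[Si](C)(C)C(C)(C)C)cc(O[Si](C)(C)C(C)(C)C)c2)[C@H](c2ccc(OC(=O)C(C)(C)C)cc2)O3)cc1 | intermediate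
28 | 3,4-dihydroxybenzaldehyde | O=Cc1ccc(O)c(O)c1 | starting material
29 | 3,4-bis(tert-butyldimethylsilyloxy)benzaldehyde | O=Cc1ccc(O[Si](C)(C)C(C)(C)C)c(O[Si](C)(C)C(C)(C)C)c1 | intermediate
30 | 3,4-bis(tert-butyldimethylsilyloxy)styrene | C=Cc1ccc(O[Si](C)(C)C(C)(C)C)c(O[Si](C)(C)C(C)(C)C)c1 | intermediate
31 | protected tetramer: the target with six aryl pivalates (C6–O and 4-aryl–O of rings A, B and C) and four aryl TBS ethers (3,5-dioxyphenyl and catechol) | CC(C)(C)C(=O)Oc1ccc([C@H]2Oc3cc(OC(=O)C(C)(C)C)cc([C@@H]4c5c(/C=C/c6ccc(O[Si](C)(C)C(C)(C)C)c(O[Si](C)(C)C(C)(C)C)c6)cc(OC(=O)C(C)(C)C)cc5O[C@H]4c4ccc(OC(=O)C(C)(C)C)cc4)c3[C@@H]2c2cc(OC(=O)C(C)(C)C)cc3c2[C@@H](c2cc(O[Si](C)(C)C(C)(C)C)cc(O[Si](C)(C)C(C)(C)C)c2)[C@H](c2ccc(OC(=O)C(C)(C)C)cc2)O3)cc1 | intermediate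
32 | CNP0099535.1 (ring A 2S,3S; ring B 2R,3R; ring C 2R,3R; E alkene) | Oc1ccc([C@H]2Oc3cc(O)cc([C@@H]4c5c(/C=C/c6ccc(O)c(O)c6)cc(O)cc5O[C@H]4c4ccc(O)cc4)c3[C@@H]2c2cc(O)cc3c2[C@@H](c2cc(O)cc(O)c2)[C@H](c2ccc(O)cc2)O3)cc1 | target

**Count and risks**

Total steps: 24. Longest linear sequence: 16 steps (steps 6–10, 12–20, 23 and 24, from (2R)-naringenin 8).

Steps most likely to fail:

1. Step 18. The triflate of 24 sits next to ring A C3, which already carries the whole ring C unit. Oxidative addition and radical capture at so crowded an arylnickel centre may be slow, so that the redox-active ester is used up by reduction or dimerisation of its benzylic radical and the triflate is returned or reduced. The fallback changes the order of bond construction, so that the ring A triflate reacts while its C3 neighbour is only an ester. It sets out from 5: hydrogenolysis should give the ring A phenol ester F6 and triflation the ring A triflate ester F7. Reductive coupling of F7 with 14 under the conditions of step 15 should give the ring B–ring A dimer ester F8. LiI demethylation should give the dimer acid F9 and N-hydroxyphthalimide with DIC the dimer redox-active ester F10. F10 is then coupled with the ring C triflate 21 under the same nickel conditions, and the route is rejoined at 25.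

2. Step 15. The arylnickel species from 21 is flanked by ring C C3 with its 3,5-bis(silyloxy)phenyl group. Capture of the ring A radical may be outrun by homocoupling or reduction of the radical, or may lose its trans selectivity. The fallback couples 7 with a less hindered triflate and introduces the 3,5-dioxyphenyl group afterwards. It sets out from 12: hydrogenolysis should give the ring C phenol ester F1 and triflation the ring C triflate ester F2. Reductive coupling of F2 with 7 under the conditions of step 15 should give the dimer methyl ester F3. LiI demethylation should give the dimer acid F4 and N-hydroxyphthalimide with DIC the dimer redox-active ester F5. F5 is arylated with arylzinc chloride 18 under the conditions of step 12, and the route is rejoined at 22.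

3. Step 23. Migratory insertion of the electron-rich styrene at the crowded arylpalladium centre of 27 may be slow. The triflate could then be reduced or hydrolysed, or the branched 1,1-diarylethene could form through the cationic pathway. The fallback transfers only a vinyl group to the hindered carbon and lets an unhindered arene be the electrophile. It sets out from 27: Stille coupling with tributyl(vinyl)stannane (Pd(PPh3)4, LiCl, 1,4-dioxane, 90 °C) should give the ring B vinyl trimer F11. A Heck reaction of F11 with 4-bromo-1,2-bis(tert-butyldimethylsilyloxy)benzene F12 (from 4-bromocatechol, TBSCl, imidazole) under Pd(OAc)2, P(o-tol)3 and Et3N in DMF should then place the aryl group on the terminal carbon, and the route is rejoined at 31.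

Further compounds
F1 | step 15 | methyl (2R,3R)-4-hydroxy-6-(pivaloyloxy)-2-[4-(pivaloyloxy)phenyl]-2,3-dihydrobenzofuran-3-carboxylate | CC(C)(C)C(=O)Oc1ccc([C@@H]2Oc3cc(OC(=O)C(C)(C)C)cc(O)c3[C@H]2C(=O)OC)cc1
F2 | step 15 | methyl (2R,3R)-6-(pivaloyloxy)-2-[4-(pivaloyloxy)phenyl]-4-(trifluoromethanesulfonyloxy)-2,3-dihydrobenzofuran-3-carboxylate | CC(C)(C)C(=O)Oc1ccc([C@@H]2Oc3cc(OC(=O)C(C)(C)C)cc(OS(=O)(=O)C(F)(F)F)c3[C@H]2C(=O)OC)cc1
F3 | step 15 | dimer methyl ester: 22 with CO2Me in place of the 3,5-bis(silyloxy)phenyl group at ring C C3 (2R,3R) | CC(C)(C)C(=O)Oc1ccc([C@H]2Oc3cc(OC(=O)C(C)(C)C)cc(OCc4ccccc4)c3[C@@H]2c2cc(OC(=O)C(C)(C)C)cc3c2[C@@H](C(=O)OC)[C@H](c2ccc(OC(=O)C(C)(C)C)cc2)O3)cc1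
F4 | step 15 | dimer acid: F3 with CO2H at ring C C3 | CC(C)(C)C(=O)Oc1ccc([C@H]2Oc3cc(OC(=O)C(C)(C)C)cc(OCc4ccccc4)c3[C@@H]2c2cc(OC(=O)C(C)(C)C)cc3c2[C@@H](C(=O)O)[C@H](c2ccc(OC(=O)C(C)(C)C)cc2)O3)cc1
F5 | step 15 | dimer redox-active ester: 1,3-dioxoisoindolin-2-yl ester of F4 | CC(C)(C)C(=O)Oc1ccc([C@H]2Oc3cc(OC(=O)C(C)(C)C)cc(OCc4ccccc4)c3[C@@H]2c2cc(OC(=O)C(C)(C)C)cc3c2[C@@H](C(=O)ON4C(=O)c5ccccc5C4=O)[C@H](c2ccc(OC(=O)C(C)(C)C)cc2)O3)cc1
F6 | step 18 | methyl (2S,3S)-4-hydroxy-6-(pivaloyloxy)-2-[4-(pivaloyloxy)phenyl]-2,3-dihydrobenzofuran-3-carboxylate | CC(C)(C)C(=O)Oc1ccc([C@H]2Oc3cc(OC(=O)C(C)(C)C)cc(O)c3[C@@H]2C(=O)OC)cc1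
F7 | step 18 | methyl (2S,3S)-6-(pivaloyloxy)-2-[4-(pivaloyloxy)phenyl]-4-(trifluoromethanesulfonyloxy)-2,3-dihydrobenzofuran-3-carboxylate | CC(C)(C)C(=O)Oc1ccc([C@H]2Oc3cc(OC(=O)C(C)(C)C)cc(OS(=O)(=O)C(F)(F)F)c3[C@@H]2C(=O)OC)cc1
F8 | step 18 | ring B–ring A dimer ester: methyl (2S,3S)-4-{(2R,3R)-4-(benzyloxy)-6-(pivaloyloxy)-2-[4-(pivaloyloxy)phenyl]-2,3-dihydrobenzofuran-3-yl}-6-(pivaloyloxy)-2-[4-(pivaloyloxy)phenyl]-2,3-dihydrobenzofuran-3-carboxylate | CC(C)(C)C(=O)Oc1ccc([C@H]2Oc3cc(OC(=O)C(C)(C)C)cc([C@@H]4c5c(OCc6ccccc6)cc(OC(=O)C(C)(C)C)cc5O[C@H]4c4ccc(OC(=O)C(C)(C)C)cc4)c3[C@@H]2C(=O)OC)cc1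
F9 | step 18 | ring B–ring A dimer acid: F8 with CO2H at ring A C3 | CC(C)(C)C(=O)Oc1ccc([C@H]2Oc3cc(OC(=O)C(C)(C)C)cc([C@@H]4c5c(OCc6ccccc6)cc(OC(=O)C(C)(C)C)cc5O[C@H]4c4ccc(OC(=O)C(C)(C)C)cc4)c3[C@@H]2C(=O)O)cc1
F10 | step 18 | ring B–ring A dimer redox-active ester: 1,3-dioxoisoindolin-2-yl ester of F9 | CC(C)(C)C(=O)Oc1ccc([C@H]2Oc3cc(OC(=O)C(C)(C)C)cc([C@@H]4c5c(OCc6ccccc6)cc(OC(=O)C(C)(C)C)cc5O[C@H]4c4ccc(OC(=O)C(C)(C)C)cc4)c3[C@@H]2C(=O)ON2C(=O)c3ccccc3C2=O)cc1
F11 | step 23 | ring B vinyl trimer: 27 with a vinyl group in place of the ring B C4 triflate | CC(C)(C)C(=O)Oc1ccc([C@H]2Oc3cc(OC(=O)C(C)(C)C)cc([C@@H]4c5c(C=C)cc(OC(=O)C(C)(C)C)cc5O[C@H]4c4ccc(OC(=O)C(C)(C)C)cc4)c3[C@@H]2c2cc(OC(=O)C(C)(C)C)cc3c2[C@@H](c2cc(O[Si](C)(C)C(C)(C)C)cc(O[Si](C)(C)C(C)(C)C)c2)[C@H](c2ccc(OC(=O)C(C)(C)C)cc2)O3)cc1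
F12 | step 23 | 4-bromo-1,2-bis(tert-butyldimethylsilyloxy)benzene | CC(C)(C)[Si](C)(C)Oc1ccc(Br)cc1O[Si](C)(C)C(C)(C)C
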